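**Plan**

- Rings: A is the catechol ring with its aryloxy group meta to its CH2, B the para-phenylene, C the catechol ring with its aryloxy group ortho to its CH2, D the ortho-phenylene. The enabling feature is that the ether oxygen of ring B is bonded to C5 of ring A, directly next to the free C4 hydroxyl. This ortho-aryloxyphenol is what remains when one phenol oxygen adds to the ortho carbon of a second, oxidised phenol.
- Retrosynthesis: re-methylate three hydroxyls and put two bromines back on ring B; cut the ring B O–C5 (ring A) bond, which opens the 17-membered ring to a bisphenol; cut both CH2–CH2 bridges as olefins (Wittig); cut the ring C–O–ring D ether (SNAr).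
- Forward: the ring B and ring A phosphonium salts are made; ring B is joined to ring C by a Wittig reaction, ring D is attached by SNAr, and ring A is joined by a second Wittig reaction. Both olefins are then saturated, the phenols are freed, and the only ring formed in the route, the macrocycle, closes by oxidative C–O coupling. Debromination and demethylation finish.
- Stereochemistry: the target has no stereocentre; olefin geometry is irrelevant because both double bonds are reduced.

Key step: step 12

Remark: the 17-membered ring is assumed to be conformationally mobile (no stable atropisomers), so no stereocontrol is needed; E/Z mixtures from the Wittig steps are carried forward as such.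

**Route**

Step 1
Reactants: 1 3,5-dibromo-4-hydroxybenzaldehyde
Product: 2 3,5-dibromo-4-(methoxymethoxy)benzaldehyde
Conditions: MOMCl, K2CO3, DMF, 0 °C → rt
Reagents that add atoms: chloromethyl methyl ether, COCCl
Why: Williamson-type O-alkylation of the acidic phenoxide with a small, very reactive alpha-chloro ether gives an acetal that tolerates ylides, hot carbonate and diimide and is later removed by acid without touching aryl bromides or methyl ethers.

Step 2
Reactants: 2 3,5-dibromo-4-(methoxymethoxy)benzaldehyde
Product: 3 [3,5-dibromo-4-(methoxymethoxy)phenyl]methanol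
Conditions: NaBH4, MeOH–THF, 0 °C
Reagents that add atoms: none
Why: Borohydride reduction of an aryl aldehyde to the benzylic alcohol is chemoselective over aryl bromides and the acetal.

Step 3
Reactants: 3 [3,5-dibromo-4-(methoxymethoxy)phenyl]methanol
Product: 5 {[3,5-dibromo-4-(methoxymethoxy)phenyl]methyl}triphenylphosphonium bromide (ring B salt), via benzylic bromide 4 (not isolated)
Conditions: NBS, PPh3, CH2Cl2, 0 °C; then PPh3, toluene, 90 °C
Reagents that add atoms: N-bromosuccinimide, O=C1CCC(=O)N1Br; triphenylphosphine, c1ccc(cc1)P(c1ccccc1)c1ccccc1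
Why: Appel-type bromination under neutral conditions spares the acid-labile acetal, and the benzylic bromide is then quaternised in the same flask by SN2 attack of PPh3, the salt precipitating from toluene.

Step 4
Reactants: 6 5-bromovanillin (3-bromo-4-hydroxy-5-methoxybenzaldehyde)
Product: 7 3-bromo-5-methoxy-4-(methoxymethoxy)benzaldehyde
Conditions: MOMCl, K2CO3, DMF, 0 °C → rt
Reagents that add atoms: chloromethyl methyl ether, COCCl
Why: The same Williamson-type O-alkylation protects the ring A phenol as an acetal orthogonal to the methyl ether and the aryl bromide.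

Step 5
Reactants: 7 3-bromo-5-methoxy-4-(methoxymethoxy)benzaldehyde
Product: 8 [3-bromo-5-methoxy-4-(methoxymethoxy)phenyl]methanol
Conditions: NaBH4, MeOH–THF, 0 °C
Reagents that add atoms: none
Why: Chemoselective borohydride reduction of the aldehyde to the benzylic alcohol.

Step 6
Reactants: 8 [3-bromo-5-methoxy-4-(methoxymethoxy)phenyl]methanol
Product: 10 {[3-bromo-5-methoxy-4-(methoxymethoxy)phenyl]methyl}triphenylphosphonium bromide (ring A salt), via benzylic bromide 9 (not isolated)
Conditions: NBS, PPh3, CH2Cl2, 0 °C; then PPh3, toluene, 90 °C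
Reagents that add atoms: N-bromosuccinimide, O=C1CCC(=O)N1Br; triphenylphosphine, c1ccc(cc1)P(c1ccccc1)c1ccccc1
Why: Appel-type bromination followed by SN2 quaternisation as in step 3; adding NBS in portions to the alcohol–phosphine mixture keeps free brominating agent away from the electron-rich ring.

Step 7
Reactants: 5 ring B salt; 11 2-hydroxy-3,4-dimethoxybenzaldehyde
Product: 13 6-{2-[3,5-dibromo-4-(methoxymethoxy)phenyl]ethenyl}-2,3-dimethoxyphenol (E/Z mixture), via phosphorus ylide 12 (not isolated)
Conditions: 5 (1.2 equiv), KOtBu, THF, 0 °C; then 11 pre-treated with KOtBu (1 equiv), 0 → 50 °C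
Reagents that add atoms: none
Why: Wittig olefination with a semi-stabilised benzylide, run on the salicylaldehyde as its phenoxide (one extra equivalent of base), is an established way to 2-hydroxystilbenes, and it leaves the ring C hydroxyl free for the next step.

Step 8
Reactants: 13 hydroxystilbene; 14 2-fluorobenzaldehyde
Product: 15 2-(6-{2-[3,5-dibromo-4-(methoxymethoxy)phenyl]ethenyl}-2,3-dimethoxyphenoxy)benzaldehyde (E/Z mixture)
Conditions: K2CO3, DMF, 120 °C
Reagents that add atoms: none
Why: Nucleophilic aromatic substitution (SNAr): the ortho-formyl group activates the C–F bond towards the phenoxide, whereas the unactivated aryl bromides are inert.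

Step 9
Reactants: 15 diaryl ether aldehyde; 10 ring A salt
Product: 17 2-bromo-4-{2-[2-(6-{2-[3,5-dibromo-4-(methoxymethoxy)phenyl]ethenyl}-2,3-dimethoxyphenoxy)phenyl]ethenyl}-6-methoxy-1-(methoxymethoxy)benzene (mixture of olefin isomers), via phosphorus ylide 16 (not isolated)
Conditions: 10, KOtBu, THF, 0 °C; then 15, 0 °C → rt
Reagents that add atoms: none
Why: A second Wittig olefination of an unhindered aryl aldehyde with a semi-stabilised ylide attaches ring A and completes the carbon skeleton.

Step 10
Reactants: 17 bis-stilbene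
Product: 18 2-bromo-4-{2-[2-(6-{2-[3,5-dibromo-4-(methoxymethoxy)phenyl]ethyl}-2,3-dimethoxyphenoxy)phenyl]ethyl}-6-methoxy-1-(methoxymethoxy)benzene
Conditions: TsNHNH2 (excess, in portions), NaOAc, DME–H2O, reflux
Reagents that add atoms: none
Why: Diimide reduction: diimide generated in the flask delivers H2 to both stilbene double bonds by concerted syn transfer and, unlike catalytic hydrogenation, leaves the three C–Br bonds intact.

Step 11
Reactants: 18 bis-MOM tribromide
Product: 19 2-bromo-4-[2-(2-{6-[2-(3,5-dibromo-4-hydroxyphenyl)ethyl]-2,3-dimethoxyphenoxy}phenyl)ethyl]-6-methoxyphenol (open-chain tribromo bisphenol)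
Conditions: conc. HCl (cat.), MeOH–THF, 50 °C
Reagents that add atoms: none
Why: Acid-catalysed transacetalisation to dimethoxymethane frees both phenols, while aryl methyl ethers, the diaryl ether and the aryl bromides do not react.

Step 12
Reactants: 19 open-chain tribromo bisphenol
Product: 21 macrocyclic dibromo diaryl ether (ring A 4-hydroxy-3-methoxy-5-aryloxy; ring B 2,6-dibromo-1,4-phenylene), via macrocyclic bromodienone 20 (not isolated)
Conditions: Tl(NO3)3·3H2O, MeOH–THF, high dilution, –20 → 0 °C; then Zn dust, AcOH, rt
Reagents that add atoms: none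
Why: Trivalent thallium should take two electrons from the ring A phenol through an aryloxythallium species to a phenoxonium-type cation, the ring B hydroxyl adds to its bromine-bearing ortho carbon to give the 6-aryloxy-6-bromocyclohexa-2,4-dienone 20 (methanol adducts formed alongside lie on the same manifold), and zinc in acetic acid cleaves the C–Br bond alpha to the carbonyl so that the ring rearomatises to the ortho-aryloxyphenol. The closest known reaction type is the Tl(NO3)3 oxidation of ortho-halophenols to macrocyclic diaryl ethers with zinc work-up, as used for isodityrosine-type rings. The 17-membered ring closes by intramolecular C–O bond formation between the ring B oxygen as nucleophile and C5 of ring A as electrophile, favoured by high dilution. No stereocentre remains, since the sp3 carbon of 20 forms as a racemate and becomes planar again on reduction. The step needs oxidation of ring A and not ring B (the methoxy donor on ring A against two bromine acceptors on ring B), attack through oxygen and not carbon of ring B (both its ortho positions carry bromine), and attack at the C–Br carbon of ring A and not its C–OMe or para carbon; only the bromine-bearing carbon has a leaving group whose loss restores aromaticity with the new C–O bond kept, and adducts at the other positions are ketals that zinc should return to 19 for recycling.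

Step 13
Reactants: 21 macrocyclic dibromo diaryl ether
Product: 22 debrominated macrocycle (tri-O-methyl ether of the target with free ring A C4 hydroxyl)
Conditions: H2 (1 atm), palladium on carbon (10% Pd/C), NaOAc, MeOH–EtOAc, rt
Reagents that add atoms: none
Why: Palladium-catalysed hydrogenolysis of aryl C–Br bonds, with NaOAc taking up the HBr, should remove both ring B bromines while diaryl ethers, methyl ethers and the phenol persist.

Step 14
Reactants: 22 debrominated macrocycle
Product: 23 target macrocyclic bis(bibenzyl) tetraphenol (CNP0114693.0)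
Conditions: BBr3, CH2Cl2, –78 °C → rt; then H2O
Reagents that add atoms: none
Why: Lewis-acid ether cleavage: BBr3 binds each methoxy oxygen and bromide removes the methyl group by SN2, which the diaryl ether linkages cannot undergo, so aqueous work-up releases both catechols.

**Compound list**

1 | 3,5-dibromo-4-hydroxybenzaldehyde | O=Cc1cc(Br)c(O)c(Br)c1 | starting material
2 | 3,5-dibromo-4-(methoxymethoxy)benzaldehyde | COCOc1c(Br)cc(C=O)cc1Br | intermediate
3 | [3,5-dibromo-4-(methoxymethoxy)phenyl]methanol | COCOc1c(Br)cc(CO)cc1Br | intermediate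
4 | 1,3-dibromo-5-(bromomethyl)-2-(methoxymethoxy)benzene (formed in the flask) | COCOc1c(Br)cc(CBr)cc1Br | intermediate
5 | {[3,5-dibromo-4-(methoxymethoxy)phenyl]methyl}triphenylphosphonium bromide (ring B salt) | COCOc1c(Br)cc(C[P+](c2ccccc2)(c2ccccc2)c2ccccc2)cc1Br.[Br-] | intermediate
6 | 5-bromovanillin (3-bromo-4-hydroxy-5-methoxybenzaldehyde) | COc1cc(C=O)cc(Br)c1O | starting material
7 | 3-bromo-5-methoxy-4-(methoxymethoxy)benzaldehyde | COCOc1c(Br)cc(C=O)cc1OC | intermediate
8 | [3-bromo-5-methoxy-4-(methoxymethoxy)phenyl]methanol | COCOc1c(Br)cc(CO)cc1OC | intermediate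
9 | 1-bromo-5-(bromomethyl)-3-methoxy-2-(methoxymethoxy)benzene (formed in the flask) | COCOc1c(Br)cc(CBr)cc1OC | intermediate
10 | {[3-bromo-5-methoxy-4-(methoxymethoxy)phenyl]methyl}triphenylphosphonium bromide (ring A salt) | COCOc1c(Br)cc(C[P+](c2ccccc2)(c2ccccc2)c2ccccc2)cc1OC.[Br-] | intermediate
11 | 2-hydroxy-3,4-dimethoxybenzaldehyde | COc1ccc(C=O)c(O)c1OC | starting material
12 | {[3,5-dibromo-4-(methoxymethoxy)phenyl]methylidene}triphenylphosphorane (ring B ylide, formed in the flask) | COCOc1c(Br)cc(C=P(c2ccccc2)(c2ccccc2)c2ccccc2)cc1Br | intermediate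
13 | 6-{2-[3,5-dibromo-4-(methoxymethoxy)phenyl]ethenyl}-2,3-dimethoxyphenol, E/Z mixture | COCOc1c(Br)cc(C=Cc2ccc(OC)c(OC)c2O)cc1Br | intermediate
14 | 2-fluorobenzaldehyde | O=Cc1ccccc1F | starting material
15 | 2-(6-{2-[3,5-dibromo-4-(methoxymethoxy)phenyl]ethenyl}-2,3-dimethoxyphenoxy)benzaldehyde, E/Z mixture | COCOc1c(Br)cc(C=Cc2ccc(OC)c(OC)c2Oc2ccccc2C=O)cc1Br | intermediate
16 | {[3-bromo-5-methoxy-4-(methoxymethoxy)phenyl]methylidene}triphenylphosphorane (ring A ylide, formed in the flask) | COCOc1c(Br)cc(C=P(c2ccccc2)(c2ccccc2)c2ccccc2)cc1OC | intermediate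
17 | 2-bromo-4-{2-[2-(6-{2-[3,5-dibromo-4-(methoxymethoxy)phenyl]ethenyl}-2,3-dimethoxyphenoxy)phenyl]ethenyl}-6-methoxy-1-(methoxymethoxy)benzene, mixture of olefin isomers | COCOc1c(Br)cc(C=Cc2ccc(OC)c(OC)c2Oc2ccccc2C=Cc2cc(Br)c(OCOC)c(OC)c2)cc1Br | intermediate
18 | 2-bromo-4-{2-[2-(6-{2-[3,5-dibromo-4-(methoxymethoxy)phenyl]ethyl}-2,3-dimethoxyphenoxy)phenyl]ethyl}-6-methoxy-1-(methoxymethoxy)benzene | COCOc1c(Br)cc(CCc2ccc(OC)c(OC)c2Oc2ccccc2CCc2cc(Br)c(OCOC)c(OC)c2)cc1Br | intermediate
19 | 2-bromo-4-[2-(2-{6-[2-(3,5-dibromo-4-hydroxyphenyl)ethyl]-2,3-dimethoxyphenoxy}phenyl)ethyl]-6-methoxyphenol (open-chain tribromo bisphenol) | COc1cc(CCc2ccccc2Oc2c(CCc3cc(Br)c(O)c(Br)c3)ccc(OC)c2OC)cc(Br)c1O | intermediate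
20 | macrocyclic bromodienone: 17-membered ring in which ring A is a 6-aryloxy-6-bromo-2-methoxycyclohexa-2,4-dien-1-one (racemic at the bromine-bearing carbon, CH2CH2 to ring D at C4), ring B is 2,6-dibromo-1,4-phenylene, ring C is 3,4-dimethoxy and ring D is 1,2-phenylene (formed in the flask) | COC1=CC2=CC(Br)(C1=O)Oc1c(Br)cc(cc1Br)CCc1ccc(OC)c(OC)c1Oc1ccccc1CC2 | intermediate
21 | macrocyclic dibromo diaryl ether: ring A 4-hydroxy-3-methoxy with C5–O–ring B and C1–CH2CH2–ring D; ring B 1,4-phenylene with bromines at both positions ortho to the ether oxygen; ring C 3,4-dimethoxy with C1–CH2CH2–ring B and C2–O–ring D; ring D 1,2-phenylene | COc1cc2cc(c1O)Oc1c(Br)cc(cc1Br)CCc1ccc(OC)c(OC)c1Oc1ccccc1CC2 | intermediate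
22 | debrominated macrocycle: as 21 with ring B unsubstituted 1,4-phenylene (tri-O-methyl ether of the target) | COc1cc2cc(c1O)Oc1ccc(cc1)CCc1ccc(OC)c(OC)c1Oc1ccccc1CC2 | intermediate
23 | CNP0114693.0: 17-membered macrocyclic bis(bibenzyl), ring A 3,4-dihydroxy-5-aryloxy, ring B 1,4-phenylene, ring C 3,4-dihydroxy-2-aryloxy, ring D 1,2-phenylene | Oc1cc2cc(c1O)Oc1ccc(cc1)CCc1ccc(O)c(O)c1Oc1ccccc1CC2 | target

**Step count and risks**

Total steps: 14. Longest linear sequence: 11 (steps 1, 2, 3, 7, 8, 9, 10, 11, 12, 13, 14).

Steps most likely to fail: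

1. Step 12. Intermolecular C–O and C–C coupling and over-oxidation of the electron-rich rings may outrun the slow 17-membered ring closure, or the ring B oxygen may add at the wrong carbon of oxidised ring A so that zinc only regenerates open-chain material. The fallback closes the same ether bond by intramolecular copper-mediated Ullmann etherification. It sets out from 13 and comes back at 22.
   - Hydrogenation of 13 (H2, palladium on carbon, NaOAc) saturates the olefin and removes both ring B bromines to give 6-{2-[4-(methoxymethoxy)phenyl]ethyl}-2,3-dimethoxyphenol F1.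
   - SNAr with 14 (K2CO3, DMF, 120 °C) gives 2-(6-{2-[4-(methoxymethoxy)phenyl]ethyl}-2,3-dimethoxyphenoxy)benzaldehyde F2.
   - Aqueous HCl in THF frees the ring B phenol, giving 2-{6-[2-(4-hydroxyphenyl)ethyl]-2,3-dimethoxyphenoxy}benzaldehyde F3.
   - Wittig reaction with ylide 16 (one extra equivalent to cover the remote phenol) gives 4-{2-[2-(2-{2-[3-bromo-5-methoxy-4-(methoxymethoxy)phenyl]ethenyl}phenoxy)-3,4-dimethoxyphenyl]ethyl}phenol F4.
   - Diimide reduction gives 4-{2-[2-(2-{2-[3-bromo-5-methoxy-4-(methoxymethoxy)phenyl]ethyl}phenoxy)-3,4-dimethoxyphenyl]ethyl}phenol F5, which holds one aryl bromide (ring A, next to the acetal) and one free phenol (ring B).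
   - CuI, N,N-dimethylglycine and Cs2CO3 in dioxane at 100 °C under high dilution should close the ring to the macrocyclic ring A methoxymethyl ether F6.
   - HCl in MeOH removes the acetal and delivers 22.

2. Step 7. Olefination may stall because the aldehyde is deactivated as its ortho-phenoxide and excess ylide is consumed as base. The fallback reverses the order of ether formation and olefination. It sets out from 11 and comes back at 15.
   - SNAr of 11 with 2-fluorobenzonitrile (K2CO3, DMF, 120 °C) gives 2-(6-formyl-2,3-dimethoxyphenoxy)benzonitrile F7, in which only ring C carries an aldehyde.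
   - Wittig reaction with ylide 12 gives 2-(6-{2-[3,5-dibromo-4-(methoxymethoxy)phenyl]ethenyl}-2,3-dimethoxyphenoxy)benzonitrile F8.
   - iBu2AlH in toluene at –78 °C with aqueous acid work-up converts the nitrile into the aldehyde 15.

3. Step 8. Substitution at the doubly flanked phenoxide may be slow, and prolonged heating may degrade the aldehyde partner. The fallback forms the same C–O bond by oxidative copper coupling instead of SNAr. It sets out from 13 and comes back at 15: Chan–Lam O-arylation of 13 with (2-formylphenyl)boronic acid (Cu(OAc)2, pyridine, 4 Å molecular sieves, CH2Cl2, air, rt) gives 15 directly, and the aryl bromides are tolerated.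

**Further compounds**

F1 | step 12 | 6-{2-[4-(methoxymethoxy)phenyl]ethyl}-2,3-dimethoxyphenol | COCOc1ccc(CCc2ccc(OC)c(OC)c2O)cc1
F2 | step 12 | 2-(6-{2-[4-(methoxymethoxy)phenyl]ethyl}-2,3-dimethoxyphenoxy)benzaldehyde | COCOc1ccc(CCc2ccc(OC)c(OC)c2Oc2ccccc2C=O)cc1
F3 | step 12 | 2-{6-[2-(4-hydroxyphenyl)ethyl]-2,3-dimethoxyphenoxy}benzaldehyde | O=Cc1ccccc1Oc1c(CCc2ccc(O)cc2)ccc(OC)c1OC
F4 | step 12 | 4-{2-[2-(2-{2-[3-bromo-5-methoxy-4-(methoxymethoxy)phenyl]ethenyl}phenoxy)-3,4-dimethoxyphenyl]ethyl}phenol, E/Z mixture | COCOc1c(Br)cc(C=Cc2ccccc2Oc2c(CCc3ccc(O)cc3)ccc(OC)c2OC)cc1OC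
F5 | step 12 | 4-{2-[2-(2-{2-[3-bromo-5-methoxy-4-(methoxymethoxy)phenyl]ethyl}phenoxy)-3,4-dimethoxyphenyl]ethyl}phenol | COCOc1c(Br)cc(CCc2ccccc2Oc2c(CCc3ccc(O)cc3)ccc(OC)c2OC)cc1OC
F6 | step 12 | macrocyclic ring A methoxymethyl ether: as 22 with the ring A C4 hydroxyl carried as OCH2OCH3 | COCOc1c(OC)cc2cc1Oc1ccc(cc1)CCc1ccc(OC)c(OC)c1Oc1ccccc1CC2
F7 | step 7 | 2-(6-formyl-2,3-dimethoxyphenoxy)benzonitrile | N#Cc1ccccc1Oc1c(C=O)ccc(OC)c1OC
F8 | step 7 | 2-(6-{2-[3,5-dibromo-4-(methoxymethoxy)phenyl]ethenyl}-2,3-dimethoxyphenoxy)benzonitrile, E/Z mixture | COCOc1c(Br)cc(C=Cc2ccc(OC)c(OC)c2Oc2ccccc2C#N)cc1Br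
F0 | step 8 | none | none
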